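Everything rests on opening rings A and B together in one retro-[2+2+2]. In ring A the fusion carbons C4a and C8a are flanked by C5–H and C8–H, and C6 and C7 carry oxygen. This pattern results when an ethynyl group on C1 and one on the C4 methylene combine with a symmetrical alkyne bearing two heteroatom handles. One ruthenium-catalysed cocyclisation with bis(pinacolboryl)ethyne forms C4a–C8a, C5–C6 and C7–C8, closes both rings and leaves two C–B bonds as masked methoxy groups. The precursor is an open-chain 1,7-diyne already carrying the veratryl group, both methoxymethyl arms and all three stereocentres. These are set by an auxiliary-controlled Nicholas alkylation and a trans-selective lactone propargylation.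

Key step: step 10

Remarks on the chemistry
- Tetralin numbering is used for the future ring atoms throughout: C1 bears the aryl group, C2 and C3 bear CH2OMe, and C4 is CH2.
- The target SMILES reads (1S,2S,3S). The aryl group at C1 and CH2OMe at C2 are cis; the two CH2OMe groups are trans.
- Descriptor correction: the open-chain terminal diyne with this geometry is (3R,4S,5S), not 3S. At its C3 the aryl group outranks ethynyl, whereas in the tetralin C8a outranks the aryl group. The label therefore changes from R to S on cyclisation with no change in space. With C-silyl caps the alkynyl branch outranks aryl and the same centre reads S.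
- Assumption: a dibutylboron imide enolate meets a non-coordinating carbocation in its internally chelated form, with the facial sense of an Evans alkylation. This fixes the (S)-auxiliary.

Step 1
Reactants: 1 4-tert-butoxy-4-oxobutanoic acid (mono-tert-butyl succinate); 2 (S)-4-benzyl-2-oxazolidinone
Product: 4 tert-butyl 4-[(4S)-4-benzyl-2-oxo-1,3-oxazolidin-3-yl]-4-oxobutanoate, via mixed pivalic anhydride 3 (not isolated)
Conditions: PivCl, Et3N, THF, −20 °C; then LiCl, 2, −20 °C to rt
Reagents that add atoms: pivaloyl chloride, CC(C)(C)C(=O)Cl (its acyl group is held only in 3)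
Why: N-Acylation of an Evans oxazolidinone through a mixed anhydride, in which the hindered pivaloyl carbonyl directs the LiCl-activated oxazolidinone to the succinyl carbonyl and the tert-butyl ester stays inert.

Step 2
Reactants: 5 veratraldehyde; 6 trimethylsilylacetylene
Product: 9 racemic 1-(3,4-dimethoxyphenyl)-3-(trimethylsilyl)prop-2-yn-1-yl acetate, via lithium acetylide 7 (not isolated), via lithium alkoxide 8 (not isolated)
Conditions: 6, n-BuLi, THF, −78 °C; 5, −78 to 0 °C; then Ac2O, 0 °C to rt
Reagents that add atoms: acetic anhydride, CC(=O)OC(C)=O; n-butyllithium, [Li]CCCC (its lithium is held only in 7 and 8)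
Why: 1,2-Addition of a lithium acetylide to an aldehyde with in situ O-acetylation, where the racemic carbinol centre is of no concern because ionisation in step 4 erases it.

Step 3
Reactants: 9 racemic propargylic acetate
Product: 10 hexacarbonyldicobalt complex of 9 (Co2(CO)6 bridging the C≡C bond; racemic)
Conditions: Co2(CO)8 (1.05 equiv), CH2Cl2, rt; filtration through silica
Reagents that add atoms: Co2(CO)8, O=C=[Co](=C=O)(=C=O)(=C=O)[Co](=C=O)(=C=O)(=C=O)=C=O
Why: Alkyne complexation by Co2(CO)8 with loss of two CO (first stage of the Nicholas reaction), isolated so that no uncomplexed acetate, which would give allenyl products, enters the Lewis acid step.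

Step 4
Reactants: 4 succinyl imide; 10 cobalt-complexed acetate
Product: 13 hexacarbonyldicobalt complex of tert-butyl (3R,4S)-3-{[(4S)-4-benzyl-2-oxo-1,3-oxazolidin-3-yl]carbonyl}-4-(3,4-dimethoxyphenyl)-6-(trimethylsilyl)hex-5-ynoate, via Z-boron enolate 11 (not isolated), via cobalt-stabilised propargylium triflate 12 (not isolated)
Conditions: 4, Bu2BOTf (1.1 equiv), i-Pr2NEt, CH2Cl2, −78 to 0 °C; then 10, Bu2BOTf (1.5 equiv), −78 to 0 °C; pH 7 buffer
Reagents that add atoms: dibutylboron triflate, CCCCB(CCCC)OS(=O)(=O)C(F)(F)F (held only in 11 and 12)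
Why: Nicholas reaction with a chiral boron enolate, in which Bu2BOTf ionises 10 to cation 12, which has lost the configuration of 9 and should interconvert between its enantiomeric forms faster than it is trapped, and 12 attacks the chelated Z-enolate 11 on the face away from the benzyl group (Evans alkylation sense, setting the future C2) through the open transition state known to give syn products from Z-boron enolates and secondary silyl-capped Co2(CO)6-propargylium ions (setting the future C1 in the relation that becomes 1,2-cis in the ring).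

Step 5
Reactants: 13 cobalt-complexed adduct
Product: 14 tert-butyl (3R,4S)-3-{[(4S)-4-benzyl-2-oxo-1,3-oxazolidin-3-yl]carbonyl}-4-(3,4-dimethoxyphenyl)-6-(trimethylsilyl)hex-5-ynoate
Conditions: Fe(NO3)3·9H2O, EtOH/THF, 0 °C to rt
Reagents that add atoms: none
Why: Oxidative decomplexation (last stage of the Nicholas sequence) with a mild trivalent-iron oxidant that removes cobalt as CO and Co(NO3)2 but is too weak to oxidise the veratryl ring and leaves the imide, tert-butyl ester, C–Si bond and both stereocentres alone.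

Step 6
Reactants: 14 alkynyl imide
Product: 16 (4R)-4-[(1S)-1-(3,4-dimethoxyphenyl)-3-(trimethylsilyl)prop-2-yn-1-yl]oxolan-2-one, via hydroxy ester 15 (not isolated)
Conditions: LiBH4, MeOH (1 equiv), Et2O/THF, 0 °C; aqueous work-up; then p-TsOH·H2O (10 mol %), toluene, 70 °C; 2 recovered
Reagents that add atoms: none
Why: Reductive removal of the Evans auxiliary, in which LiBH4 attacks the more electrophilic exocyclic imide carbonyl and spares the tert-butyl ester, followed by acid-catalysed lactonisation to the five-membered ring, neither operation touching the two stereocentres.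

Step 7
Reactants: 16 beta-substituted butyrolactone; 17 3-bromo-1-(trimethylsilyl)prop-1-yne
Product: 19 (3S,4S)-4-[(1S)-1-(3,4-dimethoxyphenyl)-3-(trimethylsilyl)prop-2-yn-1-yl]-3-[3-(trimethylsilyl)prop-2-yn-1-yl]oxolan-2-one, via lithium enolate 18 (not isolated)
Conditions: LiN(SiMe3)2, THF, −78 °C; 17, DMPU, −78 to −30 °C
Reagents that add atoms: LiN(SiMe3)2, [Li+].C[Si](C)(C)[N-][Si](C)(C)C (its lithium is held only in 18)
Why: Enolate alkylation of a beta-substituted gamma-butyrolactone as used in classical lignan lactone chemistry, where the bromide approaches anti to the bulky C4 substituent and so sets the future C3 trans to C2, while the silyl cap removes the acidic acetylenic proton of the electrophile.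

Step 8
Reactants: 19 trans-disubstituted lactone
Product: 20 (2S,3S)-2-[(1S)-1-(3,4-dimethoxyphenyl)-3-(trimethylsilyl)prop-2-yn-1-yl]-3-[3-(trimethylsilyl)prop-2-yn-1-yl]butane-1,4-diol
Conditions: LiAlH4, THF, 0 °C; Fieser work-up
Reagents that add atoms: none
Why: Hydride reduction of a lactone to the 1,4-diol, run at 0 °C where silyl alkynes that are not propargylic to an alkoxide are not hydroaluminated and no stereocentre is involved.

Step 9
Reactants: 20 bis-silyl diol
Product: 22 (3R,4S,5S)-3-(3,4-dimethoxyphenyl)-4,5-bis(methoxymethyl)octa-1,7-diyne, via bis-silyl diether 21 (not isolated)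
Conditions: Me3OBF4, 1,8-bis(dimethylamino)naphthalene, CH2Cl2, 0 °C to rt; then MeOH, K2CO3 (cat.), rt
Reagents that add atoms: trimethyloxonium tetrafluoroborate, C[O+](C)C.F[B-](F)(F)F
Why: O-Methylation with Me3OBF4 buffered by a non-nucleophilic base, followed by carbonate-catalysed methanolysis of both C(sp)–Si bonds, so that no alkoxide or acetylide ever meets the methylating agent and neither C-methylation nor propargyl–allene isomerisation at the aryl-bearing centre can intervene.

Step 10
Reactants: 22 chiral 1,7-diyne; 23 1,2-bis(4,4,5,5-tetramethyl-1,3,2-dioxaborolan-2-yl)ethyne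
Product: 25 (1S,2S,3S)-1-(3,4-dimethoxyphenyl)-2,3-bis(methoxymethyl)-6,7-bis(4,4,5,5-tetramethyl-1,3,2-dioxaborolan-2-yl)-1,2,3,4-tetrahydronaphthalene, via ruthenacyclopentadiene 24 (not isolated)
Conditions: Cp*RuCl(cod) (10 mol %), 23 (2.5 equiv), ClCH2CH2Cl, rt, Ar; 22 added by syringe pump over 8 h
Reagents that add atoms: Cp*RuCl(cod), Cc1c(C)c(C)[c-](C)c1C.[Ru+2].[Cl-].C1=CCCC=CCC1 (its Cp*RuCl fragment is held only in 24 and is released again)
Why: Loss of cod leaves a Cp*RuCl fragment (divalent ruthenium) that binds both terminal alkynes of 22 and couples them oxidatively through their internal carbons to ruthenacyclopentadiene 24 (formally tetravalent ruthenium), creating C4a–C8a; 23 then coordinates and inserts, and reductive elimination creates C5–C6 and C7–C8 and frees the catalyst. The nearest established chemistry is the transition-metal-catalysed (Ru, Co, Rh) cocyclisation of tethered diynes with alkynyl boronic esters to benzo-fused aryl boronates, in which a diborylated ethyne has been used far less often than monoboryl alkynes. Ring B closes as a six-membered carbocycle in the intramolecular oxidative coupling of two alkynes joined by the four-atom tether C1–C2–C3–C4, and ring A closes as the benzene ring when the four metallacycle carbons take up the two carbons of 23. No stereocentre is formed, and the three existing ones are spectators because the medium is neutral and at room temperature, so the propargylic-benzylic C1–H is neither deprotonated nor ionised and the 1,2-cis relation cannot relax. The selectivity required is cross-cyclotrimerisation over self-coupling of 22: the unsubstituted alkyne termini and the three branches on the tether favour fast folding to 24, syringe-pump addition keeps free 22 scarce, and 23 is in excess yet too hindered to trimerise alone. Regiochemistry is no issue because 23 is symmetrical, and its boryl groups end up beside the small C5–H and C8–H.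

Step 11
Reactants: 25 6,7-diboryl aryltetralin
Product: 26 (1S,2S,3S)-1-(3,4-dimethoxyphenyl)-6,7-dihydroxy-2,3-bis(methoxymethyl)-1,2,3,4-tetrahydronaphthalene
Conditions: NaBO3·4H2O, degassed THF/H2O, 0 °C to rt, N2; crude product carried on at once
Reagents that add atoms: NaBO3·4H2O (sodium perborate), [Na+].[Na+].O[B-]1(O)OO[B-](O)(O)OO1
Why: Oxidation of aryl boronic esters by peroxide attack on boron and 1,2-aryl migration, carried out with the weakly basic perborate under nitrogen so that the catechol meets neither strong base nor air.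

Step 12
Reactants: 26 catechol
Product: 27 (1S,2S,3S)-1-(3,4-dimethoxyphenyl)-6,7-dimethoxy-2,3-bis(methoxymethyl)-1,2,3,4-tetrahydronaphthalene (target)
Conditions: MeI, K2CO3, acetone, N2, 50 °C
Reagents that add atoms: iodomethane, CI
Why: Williamson O-methylation of both phenols with a carbonate base far too weak to deprotonate the doubly benzylic C1–H, so the configuration is retained.

Compound list
1 | 4-tert-butoxy-4-oxobutanoic acid | CC(C)(C)OC(=O)CCC(=O)O | starting material
2 | (S)-4-benzyl-2-oxazolidinone | O=C1N[C@@H](Cc2ccccc2)CO1 | starting material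
3 | 4-tert-butoxy-4-oxobutanoic pivalic anhydride | CC(C)(C)OC(=O)CCC(=O)OC(=O)C(C)(C)C | intermediate
4 | tert-butyl 4-[(4S)-4-benzyl-2-oxo-1,3-oxazolidin-3-yl]-4-oxobutanoate | CC(C)(C)OC(=O)CCC(=O)N1C(=O)OC[C@@H]1Cc1ccccc1 | intermediate
5 | veratraldehyde | COc1ccc(C=O)cc1OC | starting material
6 | trimethylsilylacetylene | C#C[Si](C)(C)C | starting material
7 | lithium (trimethylsilyl)acetylide | [Li+].[C-]#C[Si](C)(C)C | intermediate
8 | lithium 1-(3,4-dimethoxyphenyl)-3-(trimethylsilyl)prop-2-yn-1-olate (racemic) | [Li+].[O-]C(C#C[Si](C)(C)C)c1ccc(OC)c(OC)c1 | intermediate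
9 | 1-(3,4-dimethoxyphenyl)-3-(trimethylsilyl)prop-2-yn-1-yl acetate (racemic) | CC(=O)OC(C#C[Si](C)(C)C)c1ccc(OC)c(OC)c1 | intermediate
10 | hexacarbonyldicobalt complex of 9 (racemic) | CC(=O)OC(c1ccc(OC)c(OC)c1)C12C3([Si](C)(C)C)[Co]1(=C=O)(=C=O)(=C=O)[Co]23(=C=O)(=C=O)=C=O | intermediate
11 | (Z)-dibutylboron enolate of 4 | CCCCB(CCCC)O/C(=C\CC(=O)OC(C)(C)C)N1C(=O)OC[C@@H]1Cc1ccccc1 | intermediate
12 | Co2(CO)6-stabilised 1-(3,4-dimethoxyphenyl)-3-(trimethylsilyl)propargylium triflate | C[Si](C)(C)C12C3([CH+]c4ccc(OC)c(OC)c4)[Co]1(=C=O)(=C=O)(=C=O)[Co]23(=C=O)(=C=O)=C=O.[O-]S(=O)(=O)C(F)(F)F | intermediate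
13 | hexacarbonyldicobalt complex of 14 | CC(C)(C)OC(=O)C[C@@H](C(=O)N1C(=O)OC[C@@H]1Cc1ccccc1)[C@@H](c1ccc(OC)c(OC)c1)C12C3([Si](C)(C)C)[Co]1(=C=O)(=C=O)(=C=O)[Co]23(=C=O)(=C=O)=C=O | intermediate
14 | tert-butyl (3R,4S)-3-{[(4S)-4-benzyl-2-oxo-1,3-oxazolidin-3-yl]carbonyl}-4-(3,4-dimethoxyphenyl)-6-(trimethylsilyl)hex-5-ynoate | CC(C)(C)OC(=O)C[C@@H](C(=O)N1C(=O)OC[C@@H]1Cc1ccccc1)[C@@H](c1ccc(OC)c(OC)c1)C#C[Si](C)(C)C | intermediate
15 | tert-butyl (3R,4S)-4-(3,4-dimethoxyphenyl)-3-(hydroxymethyl)-6-(trimethylsilyl)hex-5-ynoate | CC(C)(C)OC(=O)C[C@@H](CO)[C@@H](c1ccc(OC)c(OC)c1)C#C[Si](C)(C)C | intermediate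
16 | (4R)-4-[(1S)-1-(3,4-dimethoxyphenyl)-3-(trimethylsilyl)prop-2-yn-1-yl]oxolan-2-one | O=C1C[C@@H](CO1)[C@@H](c1ccc(OC)c(OC)c1)C#C[Si](C)(C)C | intermediate
17 | 3-bromo-1-(trimethylsilyl)prop-1-yne | C[Si](C)(C)C#CCBr | starting material
18 | lithium enolate of 16 | [Li+].[O-]C1=C[C@@H](CO1)[C@@H](c1ccc(OC)c(OC)c1)C#C[Si](C)(C)C | intermediate
19 | (3S,4S)-4-[(1S)-1-(3,4-dimethoxyphenyl)-3-(trimethylsilyl)prop-2-yn-1-yl]-3-[3-(trimethylsilyl)prop-2-yn-1-yl]oxolan-2-one | O=C1[C@@H](CC#C[Si](C)(C)C)[C@@H](CO1)[C@@H](c1ccc(OC)c(OC)c1)C#C[Si](C)(C)C | intermediate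
20 | (2S,3S)-2-[(1S)-1-(3,4-dimethoxyphenyl)-3-(trimethylsilyl)prop-2-yn-1-yl]-3-[3-(trimethylsilyl)prop-2-yn-1-yl]butane-1,4-diol | OC[C@@H](CC#C[Si](C)(C)C)[C@@H](CO)[C@@H](c1ccc(OC)c(OC)c1)C#C[Si](C)(C)C | intermediate
21 | (3S,4S,5S)-3-(3,4-dimethoxyphenyl)-4,5-bis(methoxymethyl)-1,8-bis(trimethylsilyl)octa-1,7-diyne | COC[C@@H](CC#C[Si](C)(C)C)[C@@H](COC)[C@@H](c1ccc(OC)c(OC)c1)C#C[Si](C)(C)C | intermediate
22 | (3R,4S,5S)-3-(3,4-dimethoxyphenyl)-4,5-bis(methoxymethyl)octa-1,7-diyne | COC[C@@H](CC#C)[C@@H](COC)[C@@H](c1ccc(OC)c(OC)c1)C#C | intermediate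
23 | 1,2-bis(4,4,5,5-tetramethyl-1,3,2-dioxaborolan-2-yl)ethyne | CC1(C)OB(C#CB2OC(C)(C)C(C)(C)O2)OC1(C)C | starting material
24 | Cp*(Cl)Ru ruthenacyclopentadiene fused to ring B (Ru bound to C5 and C8; configuration as in 22) | COC[C@H]1CC2=C[Ru+](Cl)C=C2[C@H](c2ccc(OC)c(OC)c2)[C@@H]1COC.Cc1c(C)c(C)[c-](C)c1C | intermediate
25 | (1S,2S,3S)-1-(3,4-dimethoxyphenyl)-2,3-bis(methoxymethyl)-6,7-bis(pinacolboryl)-1,2,3,4-tetrahydronaphthalene | COC[C@H]1Cc2cc(B3OC(C)(C)C(C)(C)O3)c(B3OC(C)(C)C(C)(C)O3)cc2[C@H](c2ccc(OC)c(OC)c2)[C@@H]1COC | intermediate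
26 | (1S,2S,3S)-1-(3,4-dimethoxyphenyl)-6,7-dihydroxy-2,3-bis(methoxymethyl)-1,2,3,4-tetrahydronaphthalene | COC[C@H]1Cc2cc(O)c(O)cc2[C@H](c2ccc(OC)c(OC)c2)[C@@H]1COC | intermediate
27 | (1S,2S,3S)-1-(3,4-dimethoxyphenyl)-6,7-dimethoxy-2,3-bis(methoxymethyl)-1,2,3,4-tetrahydronaphthalene | COC[C@H]1Cc2cc(OC)c(OC)cc2[C@H](c2ccc(OC)c(OC)c2)[C@@H]1COC | target

Total step count: 12
Longest linear sequence: 11 steps (5 to 27, steps 2–12)

Steps most likely to fail

Step 10. Intermolecular coupling of diyne molecules with one another may outpace capture of the metallacycle by the hindered alkyne. Alternatively, the four-atom tether may close too slowly on ruthenium. The fallback reverses the order of assembly on a stoichiometric metal template.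
- 23 is first bound with Co2(CO)8 (CH2Cl2, rt) as the hexacarbonyldicobalt complex of bis(pinacolboryl)ethyne F1.
- F1 is then heated with 22 in refluxing xylene.
- Every reacting metal centre already holds the monoalkyne, so cross-selectivity no longer depends on relative rates at a catalyst.
- This is the known zerovalent-cobalt-mediated cycloaddition of complexed alkynyl boronates with tethered diynes.
- The fallback sets out from 22 and 23 and returns to the route at 25.

Step 4. Simple diastereoselection at the aryl-bearing carbon may be poor. Capture of a cation stabilised by both the cluster and the dimethoxyaryl group may also be sluggish. The fallback sets the two centres separately.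
- 5 is condensed with Meldrum's acid (Knoevenagel, piperidine/AcOH) to 5-(3,4-dimethoxybenzylidene)-2,2-dimethyl-1,3-dioxane-4,6-dione F2.
- Enantioselective rhodium-catalysed conjugate alkynylation with 6 follows, using Rh(acac)(C2H4)2 and the enantiomer of a MeO-BIPHEP-type bisphosphine that delivers the S centre. It gives 5-[(1S)-1-(3,4-dimethoxyphenyl)-3-(trimethylsilyl)prop-2-yn-1-yl]-2,2-dimethyl-1,3-dioxane-4,6-dione F3.
- Heating in DMF/H2O gives (3S)-3-(3,4-dimethoxyphenyl)-5-(trimethylsilyl)pent-4-ynoic acid F4.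
- Acylation of (R)-4-benzyl-2-oxazolidinone (PivCl, Et3N, LiCl) gives (4R)-4-benzyl-3-[(3S)-3-(3,4-dimethoxyphenyl)-5-(trimethylsilyl)pent-4-ynoyl]-1,3-oxazolidin-2-one F5.
- Evans alkylation (NaN(SiMe3)2, tert-butyl bromoacetate, THF, −78 °C) sets the future C2. It gives tert-butyl (3R,4S)-3-{[(4R)-4-benzyl-2-oxo-1,3-oxazolidin-3-yl]carbonyl}-4-(3,4-dimethoxyphenyl)-6-(trimethylsilyl)hex-5-ynoate F6.
- The antipodal auxiliary is needed because here the acetate arm is the electrophile and the arylpropargyl group sits on the enolate.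
- LiBH4 cleavage of F6 gives 15.
- The fallback sets out from 5 and 6 and returns to the route at 15.

Step 11. Oxidation may run on past the catechol to the o-quinone and ring-opened acids. One of the two crowded C–B bonds may also be lost by protodeboronation in aqueous base. The fallback never liberates the catechol.
- 25 is converted with KHF2 (MeOH/H2O) into dipotassium (1S,2S,3S)-1-(3,4-dimethoxyphenyl)-2,3-bis(methoxymethyl)-1,2,3,4-tetrahydronaphthalene-6,7-diylbis(trifluoroborate) F7.
- Both C–O bonds are then made by Chan–Lam etherification with methanol (Cu(OAc)2·H2O, DMAP, 4 Å sieves, O2, CH2Cl2/MeOH, rt).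
- The fallback sets out from 25 and returns to the route at 27.

Further compounds
F1 | step 10 | hexacarbonyldicobalt complex of bis(pinacolboryl)ethyne | CC1(C)OB(OC1(C)C)C12C3(B4OC(C)(C)C(C)(C)O4)[Co]1(=C=O)(=C=O)(=C=O)[Co]23(=C=O)(=C=O)=C=O
F2 | step 4 | 5-(3,4-dimethoxybenzylidene)-2,2-dimethyl-1,3-dioxane-4,6-dione | COc1ccc(C=C2C(=O)OC(C)(C)OC2=O)cc1OC
F3 | step 4 | 5-[(1S)-1-(3,4-dimethoxyphenyl)-3-(trimethylsilyl)prop-2-yn-1-yl]-2,2-dimethyl-1,3-dioxane-4,6-dione | CC1(C)OC(=O)C(C(=O)O1)[C@@H](c1ccc(OC)c(OC)c1)C#C[Si](C)(C)C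
F4 | step 4 | (3S)-3-(3,4-dimethoxyphenyl)-5-(trimethylsilyl)pent-4-ynoic acid | OC(=O)C[C@@H](c1ccc(OC)c(OC)c1)C#C[Si](C)(C)C
F5 | step 4 | (4R)-4-benzyl-3-[(3S)-3-(3,4-dimethoxyphenyl)-5-(trimethylsilyl)pent-4-ynoyl]-1,3-oxazolidin-2-one | O=C(C[C@@H](c1ccc(OC)c(OC)c1)C#C[Si](C)(C)C)N1C(=O)OC[C@H]1Cc1ccccc1
F6 | step 4 | tert-butyl (3R,4S)-3-{[(4R)-4-benzyl-2-oxo-1,3-oxazolidin-3-yl]carbonyl}-4-(3,4-dimethoxyphenyl)-6-(trimethylsilyl)hex-5-ynoate | CC(C)(C)OC(=O)C[C@@H](C(=O)N1C(=O)OC[C@H]1Cc1ccccc1)[C@@H](c1ccc(OC)c(OC)c1)C#C[Si](C)(C)C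
F7 | step 11 | dipotassium (1S,2S,3S)-1-(3,4-dimethoxyphenyl)-2,3-bis(methoxymethyl)-1,2,3,4-tetrahydronaphthalene-6,7-diylbis(trifluoroborate) | COC[C@H]1Cc2cc([B-](F)(F)F)c([B-](F)(F)F)cc2[C@H](c2ccc(OC)c(OC)c2)[C@@H]1COC.[K+].[K+]
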